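**Plan**

Numbering (elemane): ring C5–C10; C10 carries CH3 and the vinyl C1=C2, C5 carries C4(=C3H2)–C15H2OH, C8 carries the acyloxy group; lactone O–C6 and C7–C11(CH3)–C12(=O).
Cuts, in order: (1) the C8–O acyl bond; (2) the lactone C12–O bond together with the ring bond C6–C7; (3) C5–C10; (4) C8–C9 and the ester C6(=O)–O–C2 of the open chain.
Feature used by the key step: the trans-fused γ-lactone puts an O-bearing ring carbon (C6) next to the β-carbon (C7) of the C11–C12 propionate. In the open form both are electrophilic (aldehyde C6, enoate C7=C11), so a ketyl at C6 closes the cyclohexane and then the lactone in one operation.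
Forward: a vinylogous aldol joins C8–C9 of an acyclic C10 chain; its allylic ester with an itaconic-acid-derived C5 acid undergoes Ireland–Claisen rearrangement (C5–C10, vinyl and 2-propenyl groups at once); SmI2 forms the carbocycle first and the lactone second; acylation of O8 and deprotection finish.
Stereochemistry: C8 from the asymmetric vinylogous aldol; C5/C10 relative from the chair Claisen transition state ((E)-alkene, E(O)-enolate), absolute from a chiral boron controller; C6/C7 from the chair ketyl cyclisation; C11 by thermodynamic epimerisation; C3' from the (S)-malate-derived dioxolane ester.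

Key step: step 13

Assumption: the sense of induction of the two chiral controllers (oxazaborolidinone in step 3, diazaborolidine in step 10) is taken to be the one drawn; should either prove opposite, its enantiomer is used and nothing else changes.

**Route**

Step 1
Reactants: 1 ethyl 2-(triphenyl-λ5-phosphanylidene)propanoate; 2 2,2-dimethoxyacetaldehyde
Product: 4 ethyl (2E)-2-methyl-4-oxobut-2-enoate, via dimethyl acetal 3 (not isolated)
Conditions: CH2Cl2, rt; then 1 M HCl, THF, rt
Reagents that add atoms: water (O)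
Why: Wittig olefination with the α-methyl stabilised ylide should give the (E)-trisubstituted enoate, and acetal hydrolysis then frees the aldehyde.

Step 2
Reactants: 5 3-methylbut-2-enal
Product: 6 tert-butyl(dimethyl){[(1E)-3-methylbuta-1,3-dien-1-yl]oxy}silane
Conditions: TBSOTf, Et3N, CH2Cl2, 0 °C
Reagents that add atoms: tert-butyldimethylsilyl triflate (CC(C)(C)[Si](C)(C)OS(=O)(=O)C(F)(F)F)
Why: O-silylation of the enal with γ-deprotonation (soft enolisation) should give the (E)-silyl dienol ether.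

Step 3
Reactants: 4 ethyl (2E)-2-methyl-4-oxobut-2-enoate; 6 silyl dienol ether
Product: 7 ethyl (2E,4R,6E)-4-hydroxy-2,6-dimethyl-8-oxoocta-2,6-dienoate
Conditions: B-phenyl oxazaborolidinone from N-Ts-L-tryptophan and PhBCl2 (30 mol%), i-PrOH, EtCN, −78 °C
Reagents that add atoms: none
Why: Vinylogous Mukaiyama aldol reaction: the dienol ether attacks the Lewis-acid-bound aldehyde through its γ-carbon (C8–C9 bond, (E)-enal), and the chiral oxazaborolidinone selects the aldehyde face that gives the 4R carbinol (C8).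

Step 4
Reactants: 7 hydroxy enal
Product: 8 ethyl (2E,4R,6E)-2,6-dimethyl-8-oxo-4-[(triethylsilyl)oxy]octa-2,6-dienoate
Conditions: TESCl, imidazole, DMF, 0 °C
Reagents that add atoms: chlorotriethylsilane (CC[Si](Cl)(CC)CC)
Why: Standard silylation of the secondary allylic alcohol; the TES group is chosen so that it can later be removed in the presence of a primary TBS ether.

Step 5
Reactants: 8 TES ether enal
Product: 9 ethyl (2E,4R,6E)-8-hydroxy-2,6-dimethyl-4-[(triethylsilyl)oxy]octa-2,6-dienoate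
Conditions: NaBH4, CeCl3·7H2O, MeOH, −40 °C
Reagents that add atoms: none
Why: Luche reduction should reduce the enal 1,2 to the (E)-allylic alcohol and leave the enoate ester untouched.

Step 6
Reactants: 10 4-methoxy-2-methylidene-4-oxobutanoic acid (4-methyl hydrogen itaconate)
Product: 12 methyl 3-(hydroxymethyl)but-3-enoate, via mixed anhydride 11 (not isolated)
Conditions: i-BuOCOCl, N-methylmorpholine, THF, −15 °C; then NaBH4, H2O, 0 °C; used at once in step 7
Reagents that add atoms: none
Why: Reduction of the mixed carbonic anhydride with NaBH4 should convert the free (conjugated) acid to the alcohol while the methyl ester survives; this fixes the C15 oxidation level.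

Step 7
Reactants: 12 methyl 3-(hydroxymethyl)but-3-enoate
Product: 13 methyl 3-({[tert-butyl(dimethyl)silyl]oxy}methyl)but-3-enoate
Conditions: TBSCl, imidazole, DMF, 0 °C
Reagents that add atoms: tert-butyldimethylsilyl chloride (CC(C)(C)[Si](C)(C)Cl)
Why: Silylation of the primary allylic alcohol, which also blocks lactonisation of the γ-hydroxy ester.

Step 8
Reactants: 13 TBS ether ester
Product: 15 3-({[tert-butyl(dimethyl)silyl]oxy}methyl)but-3-enoic acid, via trimethylstannyl ester 14 (not isolated)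
Conditions: Me3SnOH, 1,2-dichloroethane, 80 °C; then 1 M HCl wash
Reagents that add atoms: trimethyltin hydroxide (C[Sn](C)(C)O)
Why: Near-neutral ester hydrolysis with Me3SnOH should free the acid without base-induced migration of the β,γ-double bond into conjugation.

Step 9
Reactants: 9 allylic alcohol; 15 acid
Product: 16 ethyl (2E,4R,6E)-8-{[3-({[tert-butyl(dimethyl)silyl]oxy}methyl)but-3-enoyl]oxy}-2,6-dimethyl-4-[(triethylsilyl)oxy]octa-2,6-dienoate
Conditions: DCC, DMAP (cat.), CH2Cl2, 0 °C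
Reagents that add atoms: none
Why: Steglich esterification of the primary allylic alcohol; low temperature and catalytic DMAP keep the β,γ-unsaturated acyl unit from isomerising.

Step 10
Reactants: 16 allylic ester
Product: 19 (2S,3R,5R,6E)-2-(3-{[tert-butyl(dimethyl)silyl]oxy}prop-1-en-2-yl)-3-ethenyl-8-ethoxy-3,7-dimethyl-8-oxo-5-[(triethylsilyl)oxy]oct-6-enoic acid, via boron ketene acetal 17 (not isolated), via acyloxyborane 18 (not isolated)
Conditions: (4S,5S)-2-bromo-1,3-bis{[3,5-bis(trifluoromethyl)phenyl]sulfonyl}-4,5-diphenyl-1,3,2-diazaborolidine (1.3 equiv), Et3N, PhMe/hexane, −78 °C; then 4 °C; aqueous work-up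
Reagents that add atoms: none
Why: Ireland–Claisen rearrangement through a boron ketene acetal: soft enolisation gives the E(O)-enolate, and the chair [3,3] shift with the (E)-trisubstituted allyl unit (C9 branch equatorial, C10 methyl and the C4 unit axial) forms C5–C10 with the required relative configuration, creating the quaternary C10 with its vinyl group and the 2-propenyl unit on C5. The C2-symmetric diazaborolidine selects the enolate face, so the absolute sense is reagent-controlled and independent of the remote C8 centre.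

Step 11
Reactants: 19 acid
Product: 21 ethyl (2E,4R,6R,7S)-9-{[tert-butyl(dimethyl)silyl]oxy}-6-ethenyl-7-(hydroxymethyl)-2,6-dimethyl-8-methylidene-4-[(triethylsilyl)oxy]non-2-enoate, via acyl imidazolide 20 (not isolated)
Conditions: 1,1'-carbonyldiimidazole, THF, rt; then NaBH4, H2O, 0 °C
Reagents that add atoms: none
Why: Borohydride reduction of the acyl imidazolide should reduce the hindered acid selectively; the conjugated ethyl ester and the alkenes are not touched.

Step 12
Reactants: 21 primary alcohol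
Product: 22 ethyl (2E,4R,6R,7S)-9-{[tert-butyl(dimethyl)silyl]oxy}-6-ethenyl-7-formyl-2,6-dimethyl-8-methylidene-4-[(triethylsilyl)oxy]non-2-enoate
Conditions: Dess–Martin periodinane, CH2Cl2, 0 °C to rt; used without storage
Reagents that add atoms: none
Why: Dess–Martin oxidation is non-basic, so the α-branched β,γ-unsaturated aldehyde should form without epimerisation at C5 or migration of the double bond.

Step 13
Reactants: 22 aldehyde enoate
Product: 24 (3R,3aR,4R,6R,7S,7aS)-7-(3-{[tert-butyl(dimethyl)silyl]oxy}prop-1-en-2-yl)-6-ethenyl-3,6-dimethyl-4-[(triethylsilyl)oxy]hexahydro-1-benzofuran-2(3H)-one, via hydroxy ester 23 (not isolated)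
Conditions: SmI2 (2.5 equiv), t-BuOH (2.2 equiv), THF, −78 to 0 °C; then DBU (0.2 equiv), THF, rt
Reagents that add atoms: none
Why: SmI2 reduces the aldehyde to the C6 ketyl radical anion, which adds 6-exo-trig to C7 of the (E)-enoate; the α-ester radical is reduced to the Sm(III) enolate and protonated by t-BuOH, the Sm(III) alkoxide on C6 then acylates itself with the ethyl ester to the γ-lactone, and DBU finally equilibrates C11. The closest known reaction type is the SmI2-mediated ketyl–olefin reductive cyclisation of aldehyde-tethered enoates with in situ lactonisation, as used to turn sugar-derived hydroxy enoates into carbocycles. Both carbons joined (aldehyde C6, enoate β-carbon C7) are electrophilic, so this is a polarity-reversed union that closes the cyclohexane by radical 6-exo attack and the lactone by acyl substitution. C6 and C7 arise in a chair transition state in which the C5 side chain and the C8 silyloxy group are equatorial and the C10 methyl axial (all preset), with the ketyl oxygen and the enoate pseudo-equatorial and anti, which gives the trans-diequatorial C6–O/C7–C11 pair; C11 is set thermodynamically, its methyl turning away from the C8 branch. The step needs electron transfer to the aldehyde rather than to the γ-silyloxy enoate, which the much easier reduction of the aldehyde at −78 °C without HMPA should secure.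

Step 14
Reactants: 24 TES ether lactone
Product: 25 (3R,3aS,4R,6R,7S,7aS)-7-(3-{[tert-butyl(dimethyl)silyl]oxy}prop-1-en-2-yl)-6-ethenyl-4-hydroxy-3,6-dimethylhexahydro-1-benzofuran-2(3H)-one
Conditions: PPTS (cat.), MeOH/CH2Cl2, 0 °C
Reagents that add atoms: none
Why: Acid-catalysed methanolysis should cleave the far more labile secondary TES ether and leave the primary TBS ether and the lactone.

Step 15
Reactants: 26 methyl [(4S)-2,2-dimethyl-1,3-dioxolan-4-yl]acetate
Product: 29 methyl 2-[(4S)-2,2-dimethyl-1,3-dioxolan-4-yl]prop-2-enoate, via Mannich base 27 (not isolated), via ammonium iodide 28 (not isolated)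
Conditions: LDA, THF, −78 °C; Eschenmoser's salt, −78 °C; then MeI, MeOH, rt; then K2CO3, CH2Cl2/H2O, rt
Reagents that add atoms: N,N-dimethylmethyleneiminium iodide (C=[N+](C)C.[I-])
Why: α-Methylenation by Mannich reaction of the ester enolate, N-quaternisation and β-elimination; the dioxolane stereocentre (C3') is not involved.

Step 16
Reactants: 29 acrylate ester
Product: 30 2-[(4S)-2,2-dimethyl-1,3-dioxolan-4-yl]prop-2-enoic acid
Conditions: LiOH, THF/H2O, 0 °C; then 1 M HCl to pH 3
Reagents that add atoms: lithium hydroxide ([Li+].[OH-])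
Why: Saponification of the methyl ester; the acetonide is stable to base and to the brief mild acidification.

Step 17
Reactants: 30 side-chain acid; 25 alcohol
Product: 32 (3R,3aS,4R,6R,7S,7aS)-7-(3-{[tert-butyl(dimethyl)silyl]oxy}prop-1-en-2-yl)-6-ethenyl-3,6-dimethyl-2-oxooctahydro-1-benzofuran-4-yl 2-[(4S)-2,2-dimethyl-1,3-dioxolan-4-yl]prop-2-enoate, via mixed anhydride 31 (not isolated)
Conditions: 2,4,6-trichlorobenzoyl chloride, Et3N, THF, rt; then 25, DMAP, PhMe, rt
Reagents that add atoms: none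
Why: Yamaguchi esterification: DMAP-mediated acyl transfer from the mixed anhydride should acylate the hindered equatorial C8 hydroxyl with retention.

Step 18
Reactants: 32 protected ester
Product: 33 target, (3R,3aS,4R,6R,7S,7aS)-6-ethenyl-7-(3-hydroxyprop-1-en-2-yl)-3,6-dimethyl-2-oxooctahydro-1-benzofuran-4-yl (3S)-3,4-dihydroxy-2-methylidenebutanoate
Conditions: AcOH/THF/H2O (3:1:1), 45 °C
Reagents that add atoms: none
Why: Mild aqueous acid should cleave the primary allylic TBS ether and the terminal acetonide together, while the lactone, the acrylate ester and the 1,1-disubstituted alkenes are stable.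

**Compound list**

1 | ethyl 2-(triphenyl-λ5-phosphanylidene)propanoate | CCOC(=O)C(C)=P(c1ccccc1)(c1ccccc1)c1ccccc1 | starting material
2 | 2,2-dimethoxyacetaldehyde | COC(OC)C=O | starting material
3 | ethyl (2E)-4,4-dimethoxy-2-methylbut-2-enoate | CCOC(=O)/C(C)=C/C(OC)OC | intermediate
4 | ethyl (2E)-2-methyl-4-oxobut-2-enoate | CCOC(=O)/C(C)=C/C=O | intermediate
5 | 3-methylbut-2-enal | CC(C)=CC=O | starting material
6 | tert-butyl(dimethyl){[(1E)-3-methylbuta-1,3-dien-1-yl]oxy}silane | C=C(C)/C=C/O[Si](C)(C)C(C)(C)C | intermediate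
7 | ethyl (2E,4R,6E)-4-hydroxy-2,6-dimethyl-8-oxoocta-2,6-dienoate | O=C/C=C(\C)C[C@@H](O)/C=C(\C)C(=O)OCC | intermediate
8 | ethyl (2E,4R,6E)-2,6-dimethyl-8-oxo-4-[(triethylsilyl)oxy]octa-2,6-dienoate | O=C/C=C(\C)C[C@@H](O[Si](CC)(CC)CC)/C=C(\C)C(=O)OCC | intermediate
9 | ethyl (2E,4R,6E)-8-hydroxy-2,6-dimethyl-4-[(triethylsilyl)oxy]octa-2,6-dienoate | OC/C=C(\C)C[C@@H](O[Si](CC)(CC)CC)/C=C(\C)C(=O)OCC | intermediate
10 | 4-methoxy-2-methylidene-4-oxobutanoic acid (4-methyl hydrogen itaconate) | COC(=O)CC(=C)C(O)=O | starting material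
11 | mixed isobutyl carbonic anhydride of 10 | COC(=O)CC(=C)C(=O)OC(=O)OCC(C)C | intermediate
12 | methyl 3-(hydroxymethyl)but-3-enoate | COC(=O)CC(=C)CO | intermediate
13 | methyl 3-({[tert-butyl(dimethyl)silyl]oxy}methyl)but-3-enoate | COC(=O)CC(=C)CO[Si](C)(C)C(C)(C)C | intermediate
14 | trimethylstannyl 3-({[tert-butyl(dimethyl)silyl]oxy}methyl)but-3-enoate | C[Sn](C)(C)OC(=O)CC(=C)CO[Si](C)(C)C(C)(C)C | intermediate
15 | 3-({[tert-butyl(dimethyl)silyl]oxy}methyl)but-3-enoic acid | OC(=O)CC(=C)CO[Si](C)(C)C(C)(C)C | intermediate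
16 | ethyl (2E,4R,6E)-8-{[3-({[tert-butyl(dimethyl)silyl]oxy}methyl)but-3-enoyl]oxy}-2,6-dimethyl-4-[(triethylsilyl)oxy]octa-2,6-dienoate | C=C(CO[Si](C)(C)C(C)(C)C)CC(=O)OC/C=C(\C)C[C@@H](O[Si](CC)(CC)CC)/C=C(\C)C(=O)OCC | intermediate
17 | E(O)-boron ketene acetal of 16 (enolate oxygen on the boron of the (4S,5S)-diazaborolidine) | O=S(=O)(N1[C@@H](c2ccccc2)[C@@H](N(B1O/C(=C/C(=C)CO[Si](C)(C)C(C)(C)C)OC/C=C(\C)C[C@@H](O[Si](CC)(CC)CC)/C=C(\C)C(=O)OCC)S(=O)(=O)c2cc(cc(c2)C(F)(F)F)C(F)(F)F)c2ccccc2)c2cc(cc(c2)C(F)(F)F)C(F)(F)F | intermediate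
18 | acyloxyborane of acid 19 (carboxylate oxygen on the same diazaborolidine boron) | O=S(=O)(N1[C@@H](c2ccccc2)[C@@H](N(B1OC(=O)[C@H](C(=C)CO[Si](C)(C)C(C)(C)C)[C@@](C)(C=C)C[C@@H](O[Si](CC)(CC)CC)/C=C(\C)C(=O)OCC)S(=O)(=O)c2cc(cc(c2)C(F)(F)F)C(F)(F)F)c2ccccc2)c2cc(cc(c2)C(F)(F)F)C(F)(F)F | intermediate
19 | (2S,3R,5R,6E)-2-(3-{[tert-butyl(dimethyl)silyl]oxy}prop-1-en-2-yl)-3-ethenyl-8-ethoxy-3,7-dimethyl-8-oxo-5-[(triethylsilyl)oxy]oct-6-enoic acid | OC(=O)[C@H](C(=C)CO[Si](C)(C)C(C)(C)C)[C@@](C)(C=C)C[C@@H](O[Si](CC)(CC)CC)/C=C(\C)C(=O)OCC | intermediate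
20 | acyl imidazolide of 19 | O=C(n1ccnc1)[C@H](C(=C)CO[Si](C)(C)C(C)(C)C)[C@@](C)(C=C)C[C@@H](O[Si](CC)(CC)CC)/C=C(\C)C(=O)OCC | intermediate
21 | ethyl (2E,4R,6R,7S)-9-{[tert-butyl(dimethyl)silyl]oxy}-6-ethenyl-7-(hydroxymethyl)-2,6-dimethyl-8-methylidene-4-[(triethylsilyl)oxy]non-2-enoate | OC[C@H](C(=C)CO[Si](C)(C)C(C)(C)C)[C@@](C)(C=C)C[C@@H](O[Si](CC)(CC)CC)/C=C(\C)C(=O)OCC | intermediate
22 | ethyl (2E,4R,6R,7S)-9-{[tert-butyl(dimethyl)silyl]oxy}-6-ethenyl-7-formyl-2,6-dimethyl-8-methylidene-4-[(triethylsilyl)oxy]non-2-enoate | O=C[C@H](C(=C)CO[Si](C)(C)C(C)(C)C)[C@@](C)(C=C)C[C@@H](O[Si](CC)(CC)CC)/C=C(\C)C(=O)OCC | intermediate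
23 | ring-closed hydroxy ester (cyclohexanol, C6–OH and C7–CH(CH3)CO2Et trans-diequatorial, C11 not yet defined) | C=C[C@@]1(C)C[C@@H](O[Si](CC)(CC)CC)[C@H](C(C)C(=O)OCC)[C@@H](O)[C@@H]1C(=C)CO[Si](C)(C)C(C)(C)C | intermediate
24 | (3R,3aR,4R,6R,7S,7aS)-7-(3-{[tert-butyl(dimethyl)silyl]oxy}prop-1-en-2-yl)-6-ethenyl-3,6-dimethyl-4-[(triethylsilyl)oxy]hexahydro-1-benzofuran-2(3H)-one | C=C[C@@]1(C)C[C@@H](O[Si](CC)(CC)CC)[C@H]2[C@@H](OC(=O)[C@@H]2C)[C@@H]1C(=C)CO[Si](C)(C)C(C)(C)C | intermediate
25 | (3R,3aS,4R,6R,7S,7aS)-7-(3-{[tert-butyl(dimethyl)silyl]oxy}prop-1-en-2-yl)-6-ethenyl-4-hydroxy-3,6-dimethylhexahydro-1-benzofuran-2(3H)-one | C=C[C@@]1(C)C[C@@H](O)[C@H]2[C@@H](OC(=O)[C@@H]2C)[C@@H]1C(=C)CO[Si](C)(C)C(C)(C)C | intermediate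
26 | methyl [(4S)-2,2-dimethyl-1,3-dioxolan-4-yl]acetate | COC(=O)C[C@H]1COC(C)(C)O1 | starting material
27 | methyl 3-(dimethylamino)-2-[(4S)-2,2-dimethyl-1,3-dioxolan-4-yl]propanoate (Mannich base, α-centre undefined) | COC(=O)C(CN(C)C)[C@H]1COC(C)(C)O1 | intermediate
28 | N-methyl ammonium iodide of 27 | COC(=O)C(C[N+](C)(C)C)[C@H]1COC(C)(C)O1.[I-] | intermediate
29 | methyl 2-[(4S)-2,2-dimethyl-1,3-dioxolan-4-yl]prop-2-enoate | COC(=O)C(=C)[C@H]1COC(C)(C)O1 | intermediate
30 | 2-[(4S)-2,2-dimethyl-1,3-dioxolan-4-yl]prop-2-enoic acid | OC(=O)C(=C)[C@H]1COC(C)(C)O1 | intermediate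
31 | mixed 2,4,6-trichlorobenzoic anhydride of 30 | O=C(OC(=O)c1c(Cl)cc(Cl)cc1Cl)C(=C)[C@H]1COC(C)(C)O1 | intermediate
32 | (3R,3aS,4R,6R,7S,7aS)-7-(3-{[tert-butyl(dimethyl)silyl]oxy}prop-1-en-2-yl)-6-ethenyl-3,6-dimethyl-2-oxooctahydro-1-benzofuran-4-yl 2-[(4S)-2,2-dimethyl-1,3-dioxolan-4-yl]prop-2-enoate | C=C[C@@]1(C)C[C@@H](OC(=O)C(=C)[C@H]2COC(C)(C)O2)[C@H]3[C@@H](OC(=O)[C@@H]3C)[C@@H]1C(=C)CO[Si](C)(C)C(C)(C)C | intermediate
33 | (3R,3aS,4R,6R,7S,7aS)-6-ethenyl-7-(3-hydroxyprop-1-en-2-yl)-3,6-dimethyl-2-oxooctahydro-1-benzofuran-4-yl (3S)-3,4-dihydroxy-2-methylidenebutanoate | C=C[C@@]1(C)C[C@@H](OC(=O)C(=C)[C@H](O)CO)[C@H]2[C@@H](OC(=O)[C@@H]2C)[C@@H]1C(=C)CO | target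

**Count**

Total steps: 18. Longest linear sequence: 12 (steps 1, 3, 4, 5, 9, 10, 11, 12, 13, 14, 17, 18).

**Steps most likely to fail, with fallbacks**

Step 10. The boron controller may discriminate the enolate faces poorly on this β,γ-unsaturated ester, the [3,3] shift may be too slow at the temperatures that preserve selectivity, or the Lewis-acidic bromoborane may strip silyl ethers. The fallback replaces reagent control by sorting on a rigid ring; it sets out from 16 and comes back at 25. An ordinary Ireland–Claisen rearrangement of 16 (LDA, TMSCl, THF, −78 °C to rt) should give 19 together with its (2R,3S,5R) diastereomer F1, since the chair transition state fixes only the C5/C10 relationship. PPTS in MeOH removes the TES groups to give hydroxy acid F2 (from 19) and hydroxy acid F3 (from F1), which close on warming with catalytic CSA to δ-lactone F4 and δ-lactone F5; these conformationally fixed diastereomers are separated by chromatography. DIBAL (1.05 equiv, CH2Cl2, −78 °C) reduces F4 to lactol F6, the δ-lactone being expected to react before the α-branched conjugated ethyl ester. The open hydroxy-aldehyde form of F6 under the conditions of step 13 should then give 25 directly.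

Step 3. Enantioselectivity may be low, or the dienol ether may attack through its α-carbon or oligomerise the electron-poor enal 4. The fallback takes C8 from the chiral pool instead of from catalysis; it sets out from 15 and 1 and comes back at 16. Commercial (R)-4-methoxybenzyl glycidyl ether F7 is opened at the terminal carbon by lithium acetylide–ethylenediamine complex (DMSO) to alkynol F8, and TESCl/imidazole gives silyl ether F9. Zirconium-catalysed carboalumination (AlMe3, Cp2ZrCl2) with trapping by paraformaldehyde gives (E)-allylic alcohol F10, which is esterified with acid 15 (DCC, DMAP) to ester F11. DDQ removes the PMB group to give primary alcohol F12, Dess–Martin oxidation gives aldehyde F13, and Wittig reaction with ylide 1 gives 16.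

Step 13. Electron transfer to the γ-silyloxy enoate could lead to reductive β-elimination of the silyloxy group, or the trans selectivity of the ring closure could erode. The fallback replaces the ketyl radical by a polar reductive aldol and sets C8 afterwards; it sets out from 21 and comes back at 32. PPTS/MeOH converts 21 to diol F14, and Dess–Martin oxidation of both hydroxyls gives keto aldehyde F15. Stryker's reagent ([(Ph3P)CuH]6, PhMe) should deliver hydride to C11 of the 4-oxo-enoate, and the resulting C7 enolate closes on the C6 aldehyde to hydroxy keto ester F16 (not isolated), which lactonises and equilibrates at C7 and C11 with DBU to oxo lactone F17. L-Selectride (THF, −78 °C) attacks the C8 ketone from the equatorial side, away from the axial C10 methyl, to give axial alcohol F18. Mitsunobu esterification with acid 30 (DIAD, PPh3) inverts C8 and gives 32.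

**Further compounds**

F1 | step 10 | (2R,3S,5R,6E) diastereomer of acid 19 | OC(=O)[C@@H](C(=C)CO[Si](C)(C)C(C)(C)C)[C@](C)(C=C)C[C@@H](O[Si](CC)(CC)CC)/C=C(\C)C(=O)OCC
F2 | step 10 | hydroxy acid from 19 (TES removed) | OC(=O)[C@H](C(=C)CO[Si](C)(C)C(C)(C)C)[C@@](C)(C=C)C[C@@H](O)/C=C(\C)C(=O)OCC
F3 | step 10 | hydroxy acid from F1 (TES removed) | OC(=O)[C@@H](C(=C)CO[Si](C)(C)C(C)(C)C)[C@](C)(C=C)C[C@@H](O)/C=C(\C)C(=O)OCC
F4 | step 10 | δ-lactone of F2 (C6 carboxyl closed onto O8, wanted isomer) | O=C1[C@H](C(=C)CO[Si](C)(C)C(C)(C)C)[C@@](C)(C=C)C[C@H](/C=C(\C)C(=O)OCC)O1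
F5 | step 10 | δ-lactone of F3 (unwanted isomer) | O=C1[C@@H](C(=C)CO[Si](C)(C)C(C)(C)C)[C@](C)(C=C)C[C@H](/C=C(\C)C(=O)OCC)O1
F6 | step 10 | δ-lactol from F4 (anomeric centre undefined) | OC1[C@H](C(=C)CO[Si](C)(C)C(C)(C)C)[C@@](C)(C=C)C[C@H](/C=C(\C)C(=O)OCC)O1
F7 | step 3 | (R)-2-{[(4-methoxybenzyl)oxy]methyl}oxirane | C1O[C@H]1COCc1ccc(OC)cc1
F8 | step 3 | (R)-1-[(4-methoxybenzyl)oxy]pent-4-yn-2-ol | C#CC[C@@H](O)COCc1ccc(OC)cc1
F9 | step 3 | triethylsilyl ether of F8 | C#CC[C@@H](O[Si](CC)(CC)CC)COCc1ccc(OC)cc1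
F10 | step 3 | (2E,5R)-6-[(4-methoxybenzyl)oxy]-3-methyl-5-[(triethylsilyl)oxy]hex-2-en-1-ol | OC/C=C(\C)C[C@@H](O[Si](CC)(CC)CC)COCc1ccc(OC)cc1
F11 | step 3 | ester of F10 with acid 15 | C=C(CO[Si](C)(C)C(C)(C)C)CC(=O)OC/C=C(\C)C[C@@H](O[Si](CC)(CC)CC)COCc1ccc(OC)cc1
F12 | step 3 | primary alcohol from F11 (PMB removed) | C=C(CO[Si](C)(C)C(C)(C)C)CC(=O)OC/C=C(\C)C[C@@H](O[Si](CC)(CC)CC)CO
F13 | step 3 | aldehyde from F12 | C=C(CO[Si](C)(C)C(C)(C)C)CC(=O)OC/C=C(\C)C[C@@H](O[Si](CC)(CC)CC)C=O
F14 | step 13 | diol from 21 (TES removed) | OC[C@H](C(=C)CO[Si](C)(C)C(C)(C)C)[C@@](C)(C=C)C[C@@H](O)/C=C(\C)C(=O)OCC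
F15 | step 13 | keto aldehyde (C6 aldehyde, C8 ketone, (E)-4-oxo-enoate) | O=C[C@H](C(=C)CO[Si](C)(C)C(C)(C)C)[C@@](C)(C=C)CC(=O)/C=C(\C)C(=O)OCC
F16 | step 13 | hydroxy keto ester from the reductive aldol (C11 undefined) | C=C[C@@]1(C)CC(=O)[C@H](C(C)C(=O)OCC)[C@@H](O)[C@@H]1C(=C)CO[Si](C)(C)C(C)(C)C
F17 | step 13 | 8-oxo lactone | C=C[C@@]1(C)CC(=O)[C@H]2[C@@H](OC(=O)[C@@H]2C)[C@@H]1C(=C)CO[Si](C)(C)C(C)(C)C
F18 | step 13 | C8 epimer of alcohol 25 (axial hydroxyl) | C=C[C@@]1(C)C[C@H](O)[C@H]2[C@@H](OC(=O)[C@@H]2C)[C@@H]1C(=C)CO[Si](C)(C)C(C)(C)C
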